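(The numbers in the tables were generated by integration with made-up constants.)

| flask | starting complex | incoming ligand | leaving ligand | temperature | remark | time |
|---|---|---|---|---|---|---|
| larch | 0.010 M | 4 equiv | 2 equiv | 25 °C | run made earlier |  |
| birch | 0.010 M | 4 equiv | 4 equiv | 25 °C | run made earlier |  |
| ochre | 0.010 M (fed, over 25 h) | 4.00 equiv | 2.00 equiv | 25 °C | all else is in the flask from the start; the feed brings no volume worth counting | 40 h |
| teal | 0.010 M | 4.00 equiv | 2.00 equiv | 25 °C | everything together at the start | 40 h |
| green | 0.010 M | 4.00 equiv (fed, over 25 h) | 2.00 equiv | 25 °C | all else is in the flask from the start; the feed brings no volume worth counting | 40 h |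
| red | 0.010 M (fed, over 25 h) | 4.00 equiv | 2.00 equiv |  | the addition at 5 °C, then warmed to 25 °C; the feed brings no volume worth counting | 40 h |
| grey | 0.010 M | 4.00 equiv | 2.00 equiv |  | everything together at the start at 5 °C, warmed to 25 °C at 25 h | 40 h |

| run | time / h | complex with one exchanged / % |
|---|---|---|
| larch | 4.00 | 23 |
| larch | 10.0 | 19 |
| larch | 20.0 | 11 |
| larch | 30.0 | 8 |
| larch | 40.0 | 9 |
| birch | 2.50 | 18 |
| birch | 5.00 | 16 |
| birch | 8.00 | 17 |
| birch | 10.0 | 13 |
| birch | 12.0 | 10 |

(readings scatter by 1.5 percentage points)

- the best flask by amount of complex with one exchanged, in percent of the starting complex charged; "all alike" if 1.5 percentage points covers them all (ochre / teal / green / red / grey / all alike)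
- amount of complex with one exchanged at the end, in percent of the starting complex charged, ochre
- amount of complex with one exchanged at the end, in percent of the starting complex charged, teal
- amount of complex with one exchanged at the end, in percent of the starting complex charged, green
- amount of complex with one exchanged at the end, in percent of the starting complex charged, red
- amount of complex with one exchanged at the end, in percent of the starting complex charged, grey

- the numbers in the tables scatter with a standard deviation of 1.5 percentage points
- the earlier runs do not show what temperature does; that part of a forecast is a guess

At early times larch holds y, the complex with one exchanged, at 23% after 4.00 h, and birch, with more leaving ligand, holds 18% after 2.50 h. So I begin with the main step, a fast reversible first exchange whose level falls as leaving ligand rises. That step gives a flat level, but larch sinks to 11% by 20.0 h and then barely moves, reading 9% at 40.0 h. A loss that slows as the level drops suggests a loss by pairs, and then the reciprocal of y climbs in a straight line.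

Between its first reading and the mean of its last two, larch gives 0.239 h⁻¹; this hourly rise of the reciprocal of y is the loss clock, s. Birch reads 0.388 h⁻¹, faster though on a short span of scattered readings, so I tentatively take the pairs to be starting complex, which leaving ligand pushes material back towards. Run back to zero time, the larch line gives a notional first share y₀ of 29.5%, and run forward it gives teal 7.72%.

Now I add the feed. In ochre, y is supplied at y₀ spread over 25 h and lost at s times y squared. Solving that gives 19.3% at the end of the feed, and the straight line then carries ochre to 11.4%.

Then the rest. In green, starting complex stands exposed while incoming ligand trickles in. Green's pool begins as starting complex, whereas in larch I roughly count as starting complex what y₀ leaves over, so I scale the clock of the whole pool, s times y₀ or 0.0706 h⁻¹, by the inverse square of that remainder, which gives 0.142 h⁻¹, faster. Green then ends near 5.26%. For the cold I guess s falls by a factor of 4, which gives red 13.4% and grey 11.8%, so red comes out highest.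

The forecast gives ochre 10%, teal 8%, green 10%, red 13% and grey 12%, saying “Red is the likely best”, and it parts from my figures most on green.

The flasks give ochre 12.4%, teal 8.16%, green 3.89%, red 13.9% and grey 11.6%, with red best.

    complex with two exchanged + incoming ligand ⇌ leaving ligand + complex with three exchanged (K = 0.130, k = 0.242 M⁻¹ min⁻¹, Ea = 61.0 kJ mol⁻¹, ΔH = −62.0 kJ mol⁻¹)
    2 starting complex → homo dimer (k = 0.738 M⁻¹ min⁻¹, Ea = 49.0 kJ mol⁻¹)
    complex with one exchanged + incoming ligand ⇌ leaving ligand + complex with two exchanged (K = 0.370, k = 0.723 M⁻¹ min⁻¹, Ea = 58.0 kJ mol⁻¹, ΔH = −20.0 kJ mol⁻¹)
    starting complex + incoming ligand ⇌ leaving ligand + complex with one exchanged (K = 0.770, k = 0.468 M⁻¹ min⁻¹, Ea = 51.0 kJ mol⁻¹, ΔH = 14.0 kJ mol⁻¹)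
    (constants at 25 °C)

In red, the first exchange relaxes with a half-life of 0.353 h at 40.0 h, far shorter than the run, so at that time it stands as a pre-equilibrium. At that time in red, the step to homo dimer uses starting complex at 0.095 of the forward rate of that exchange. Over ochre's tail, from 21.4% of complex with one exchanged at 25.0 h to 12.4%, s reads 0.228 h⁻¹. Carried on from green's end, s gives 0.894% at 400 h, where green stands at 1.21%.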